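## Retrosynthetic overview

1. Target 8 ⇐ alcohol 7 (chemoselective O-acetylation) ⇐ acid 6 (carboxyl reduction).
2. Key disconnection, aryl–CH2 bond at C4: acid 6 ⇐ trans-lactone 4 + 4-bromo-2-methoxyphenol 5, by a light-driven Co/Ni ring-opening arylation of the lactone CH2–O bond.
3. Lactone 4 ⇐ (R)-β-methyl-γ-butyrolactone 1 + O-benzylsyringaldehyde 2, by aldol then hydrogenolysis; the purchased C4 stereocentre directs C3 trans.
4. Rings: none is built. Both arenes and the lactone ring are purchased; the lactone is opened in step 3.

Assumption: 1 (enantiopure) and 2 are catalogue items; 1 supplies the only purchased stereocentre.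

## Route

**Step 1**
Reactants: 1, (R)-4-methyldihydrofuran-2(3H)-one; 2, 4-(benzyloxy)-3,5-dimethoxybenzaldehyde
Product: 3, (3S,4R)-3-{[4-(benzyloxy)-3,5-dimethoxyphenyl](hydroxy)methyl}-4-methyldihydrofuran-2(3H)-one (3,4-trans; carbinol epimers, both carried forward)
Conditions: LDA (1.1 equiv), THF, −78 °C; then 2, −78 °C, 1 h; AcOH quench at −78 °C
Reagents that add atoms: none
Why: Aldol addition of the lactone lithium enolate; the aldehyde adds to the enolate face anti to the C4 methyl, so the new C3 centre is set trans by the purchased centre (the carbinol centre is removed in step 2).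

**Step 2**
Reactants: 3
Product: 4, (3R,4R)-3-(4-hydroxy-3,5-dimethoxybenzyl)-4-methyldihydrofuran-2(3H)-one
Conditions: H2 (3 atm), 10% Pd/C, AcOH, cat. HClO4, rt
Reagents that add atoms: none
Why: Pd-catalysed hydrogenolysis cleaves the aryl benzyl ether and the electron-rich benzylic C–OH without touching C3 or C4 (the classical aldol/hydrogenolysis entry to trans-benzylbutyrolactones); any minor cis isomer is removed here.

**Step 3**
Reactants: 4; 5, 4-bromo-2-methoxyphenol (1.5 equiv)
Product: 6, (2R,3S)-2-(4-hydroxy-3,5-dimethoxybenzyl)-4-(4-hydroxy-3-methoxyphenyl)-3-methylbutanoic acid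
Conditions: (i) HMDS, 60 °C, evaporate (transient ArO–TMS, not isolated); (ii) Co(TPP) (5 mol%), NiBr2·dme (10 mol%), dtbbpy (12 mol%), Zn (3 equiv), TMSBr (1.5 equiv), MeCN/THF, 450 nm LEDs, 45 °C; (iii) 1 M HCl
Reagents that add atoms: none (the aryl group comes from reactant 5; the silyl groups are lost on work-up)
Why: Proposed new method: Zn reduces the achiral Co(II) porphyrin to a Co(I) supernucleophile, which attacks the TMSBr/ZnBr2-activated lactone at the CH2–O carbon by SN2 (directly, or via the TMS γ-bromo ester formed reversibly by bromide), giving a primary alkyl–Co(III) that blue light homolyses to the C-radical; this is captured by (dtbbpy)Ni(Ar)Br and reductive elimination forms the aryl–CH2 bond, with the radical on a CH2 so neither stereocentre is touched. The closest known reaction type is Co(I)/Ni dual-catalytic, light-driven ring-opening arylation of epoxides and oxetanes (plus Ni cross-electrophile coupling of alkyl with aryl bromides), here extended to the unstrained C(sp3)–O bond of a γ-butyrolactone.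

**Step 4**
Reactants: 6
Product: 7, (2R,3S)-2-(4-hydroxy-3,5-dimethoxybenzyl)-4-(4-hydroxy-3-methoxyphenyl)-3-methylbutan-1-ol
Conditions: BH3·THF (5 equiv), THF, 0 °C → rt; MeOH, then aqueous work-up
Reagents that add atoms: none
Why: Borane reduces the carboxylic acid to the primary alcohol under non-basic conditions, so the α-stereocentre is not epimerised; the phenols only form borates that are cleaved on methanolysis.

**Step 5**
Reactants: 7
Product: 8, (2R,3S)-2-(4-hydroxy-3,5-dimethoxybenzyl)-4-(4-hydroxy-3-methoxyphenyl)-3-methylbutyl acetate (target)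
Conditions: EtOAc (solvent), p-TsOH·H2O (10 mol%), reflux
Reagents that add atoms: ethyl acetate, CCOC(C)=O (acetyl donor)
Why: Acid-catalysed transesterification is reversible and aryl acetates are thermodynamically disfavoured, so the acetyl ends up only on the aliphatic primary oxygen (as in the selective acetylation of tyrosol-type phenolic alcohols); no stereocentre is involved.

## Compound list

1 | (R)-4-methyldihydrofuran-2(3H)-one | C[C@H]1COC(=O)C1 | starting material
2 | 4-(benzyloxy)-3,5-dimethoxybenzaldehyde | COc1cc(C=O)cc(OC)c1OCc1ccccc1 | starting material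
3 | (3S,4R)-3-{[4-(benzyloxy)-3,5-dimethoxyphenyl](hydroxy)methyl}-4-methyldihydrofuran-2(3H)-one (carbinol epimers) | C[C@H]1COC(=O)[C@@H]1C(O)c1cc(OC)c(OCc2ccccc2)c(OC)c1 | intermediate
4 | (3R,4R)-3-(4-hydroxy-3,5-dimethoxybenzyl)-4-methyldihydrofuran-2(3H)-one | C[C@H]1COC(=O)[C@@H]1Cc1cc(OC)c(O)c(OC)c1 | intermediate
5 | 4-bromo-2-methoxyphenol | COc1cc(Br)ccc1O | starting material
6 | (2R,3S)-2-(4-hydroxy-3,5-dimethoxybenzyl)-4-(4-hydroxy-3-methoxyphenyl)-3-methylbutanoic acid | COc1cc(C[C@H](C)[C@H](C(=O)O)Cc2cc(OC)c(O)c(OC)c2)ccc1O | intermediate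
7 | (2R,3S)-2-(4-hydroxy-3,5-dimethoxybenzyl)-4-(4-hydroxy-3-methoxyphenyl)-3-methylbutan-1-ol | COc1cc(C[C@H](C)[C@H](CO)Cc2cc(OC)c(O)c(OC)c2)ccc1O | intermediate
8 | (2R,3S)-2-(4-hydroxy-3,5-dimethoxybenzyl)-4-(4-hydroxy-3-methoxyphenyl)-3-methylbutyl acetate | COc1cc(C[C@H](C)[C@H](COC(C)=O)Cc2cc(OC)c(O)c(OC)c2)ccc1O | target

## Summary

Total steps: 5. Longest linear sequence: 5 (1 → 3 → 4 → 6 → 7 → 8).

Steps most likely to fail:

1. **Step 3 (proposed new ring-opening arylation).** SN2 opening of an unstrained, β-branched lactone CH2–O may be too slow, or the radical may be lost to reduction or alkene formation. Fallback (known chemistry): open 4 with dry HBr/EtOH to the ethyl γ-bromo ester, couple it with 5 (phenols capped as TBS ethers if they interfere) by the established Ir/Ni silyl-radical ((TMS)3SiH) cross-electrophile coupling under blue light, then reduce the ester with LiAlH4 to rejoin at 7 (one extra step, plus a TBS protection and removal if the phenols must be capped).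
2. **Step 5 (chemoselective acetylation).** Conversion may stall or some phenol acetate may form. Fallback: peracetylate (Ac2O, pyridine) to the triacetate, then selectively cleave the two aryl acetates (pyrrolidine or NH4OAc in aqueous MeOH), leaving the primary alkyl acetate.
3. **Steps 1–2 (aldol/hydrogenolysis).** Trans selectivity may erode with the small β-methyl group, or acid-promoted dehydration to the benzylidene lactone followed by hydrogenation may give the cis isomer. Fallback: alkylate the enolate of 1 directly with 4-(benzyloxy)-3,5-dimethoxybenzyl bromide (from 2 by NaBH4, then PBr3), then remove the benzyl group by simple hydrogenolysis to reach 4.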